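**Retrosynthetic overview** (2-benzoxepine numbering: C1 lactone C=O, O2, C3, C4, C5, C5a, C6 to C9, C9a)
1. The target is an ester of two 9-hydroxy-9-(hydroxymethyl)-6-isopropyl-1-oxo-octahydro-2-benzoxepine-4-carboxylic acid units that are mirror images at all four stereocentres (acid unit 5aS,6R,9S,9aS; alcohol unit 5aR,6S,9R,9aR). Cut the inter-unit ester, trace each 1,2-diol back to a 9-methylidene group, and draw each antipode from one antipode of limonene by the same steps.
2. Oxepinone ring (last ring in each unit): ring-closing metathesis forms C4=C5 from a vinyl group on C5a and a 2-(acyloxymethyl)acrylate carried by the C9a carboxyl.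
3. Cyclohexane ring C5a-C6-C7-C8-C9-C9a: it is not closed as a six-ring. It comes from the cyclopentane ring of a 1-formyl-5-methylbicyclo[3.1.0]hexane-6-carboxylate by a thermal retro-ene ring expansion that takes the cyclopropane apex (future C9a) into the ring.
4. Enabling feature: C9 (with its exocyclic CH2O carbon) and C5a (with the exocyclic carbon C5) both flank C9a. An extra C9-C5a bond therefore makes C9/C9a/C5a a cyclopropane and makes H-CH2-C9-C5a-CH=O a six-atom retro-ene array. The substituents on C6, C5a and C9a are all equatorial, so the centre formed through the enol settles correctly.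
5. Ring order per unit: cyclopentene (aldol condensation) → cyclopropane plus temporary γ-lactone (tethered carbene) → cyclohexane (ring expansion) → oxepinone (metathesis). The two antipodal units are then joined.

Key step: step 9

Remark: the SMILES is read literally. The two bicyclic halves have opposite absolute configuration at every stereocentre, so both enantiomeric series are made.

**Series from (R)-limonene (alcohol unit)**

Step 1
Reactants: 1 (R)-(+)-limonene
Product: 2 (R)-p-menth-1-ene
Conditions: H2 (1 atm), RhCl(PPh3)3 (cat.), toluene-EtOH, rt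
Reagents that add atoms: none
Why: Homogeneous hydrogenation with RhCl(PPh3)3 reduces the unhindered 1,1-disubstituted isopropenyl alkene much faster than the trisubstituted ring alkene and leaves the stereocentre untouched.

Step 2
Reactants: 2 (R)-p-menth-1-ene
Product: 4 (3R)-6-oxo-3-(propan-2-yl)heptanal, via secondary ozonide 3 (not isolated)
Conditions: O3, CH2Cl2, -78 °C; then Me2S, -78 °C to rt
Reagents that add atoms: ozone, [O-][O+]=O
Why: Ozonolysis with reductive work-up cleaves the only alkene to the keto aldehyde, and the stereocentre is not enolisable.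

Step 3
Reactants: 4 (3R)-6-oxo-3-(propan-2-yl)heptanal
Product: 5 (5S)-2-methyl-5-(propan-2-yl)cyclopent-1-ene-1-carbaldehyde
Conditions: piperidine (cat.), AcOH (cat.), toluene, reflux (Dean-Stark)
Reagents that add atoms: none
Why: In this intramolecular aldol condensation the enamine of the aldehyde attacks the methyl ketone (five-membered ring), and the isopropyl-bearing centre sits on the α-carbon side of the enal and cannot epimerise.

Step 4
Reactants: 5 (5S)-2-methyl-5-(propan-2-yl)cyclopent-1-ene-1-carbaldehyde
Product: 6 [(5S)-2-methyl-5-(propan-2-yl)cyclopent-1-en-1-yl]methanol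
Conditions: NaBH4, CeCl3·7H2O, MeOH, 0 °C
Reagents that add atoms: none
Why: Luche reduction gives clean 1,2-reduction of the enal to the allylic alcohol.

Step 5
Reactants: 6 [(5S)-2-methyl-5-(propan-2-yl)cyclopent-1-en-1-yl]methanol
Product: 8 [(5S)-2-methyl-5-(propan-2-yl)cyclopent-1-en-1-yl]methyl diazoacetate, via bromoacetate 7 (not isolated)
Conditions: BrCH2COBr, NaHCO3, MeCN, 0 °C; then TsNHNHTs, DBU, THF, 0 °C
Reagents that add atoms: bromoacetyl bromide, BrCC(Br)=O; N,N'-ditosylhydrazine, Cc1ccc(cc1)S(=O)(=O)NNS(=O)(=O)c1ccc(C)cc1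
Why: O-acylation, N-alkylation of ditosylhydrazine and double sulfinate elimination (diazoacetate synthesis from a bromoacetate) proceed under mild base without touching the stereocentre.

Step 6
Reactants: 8 [(5S)-2-methyl-5-(propan-2-yl)cyclopent-1-en-1-yl]methyl diazoacetate
Product: 9 tricyclic γ-lactone of (1S,2S,5S,6S)-1-(hydroxymethyl)-5-methyl-2-(propan-2-yl)bicyclo[3.1.0]hexane-6-carboxylic acid
Conditions: Rh2(OAc)4 (cat.), CH2Cl2, reflux, slow addition of 8
Reagents that add atoms: none
Why: In this rhodium-carbenoid intramolecular cyclopropanation of an allylic diazoacetate, the five-membered tether forces the carbonyl cis to the CH2O arm (exo face, also cis to the methyl group) and the isopropyl group shields one alkene face, so the three new stereocentres are set anti to it.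

Step 7
Reactants: 9 tricyclic γ-lactone; 10 tert-butyl 2-(bromomethyl)acrylate
Product: 12 2-(tert-butoxycarbonyl)prop-2-en-1-yl (1S,2S,5S,6S)-1-(hydroxymethyl)-5-methyl-2-(propan-2-yl)bicyclo[3.1.0]hexane-6-carboxylate, via potassium carboxylate 11 (not isolated)
Conditions: KOH (1.05 equiv), MeOH-H2O, rt; evaporate; then 10, DMF, 0 °C to rt
Reagents that add atoms: potassium hydroxide, [K+].[OH-]; tert-butyl 2-(bromomethyl)acrylate (10), C=C(CBr)C(=O)OC(C)(C)C
Why: Saponification of the γ-lactone and O-alkylation of the carboxylate (SN2 and SN2' give the same ester) free the primary alcohol and install the acrylate needed later, with no stereocentre touched.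

Step 8
Reactants: 12 hydroxy ester
Product: 13 2-(tert-butoxycarbonyl)prop-2-en-1-yl (1S,2S,5S,6S)-1-formyl-5-methyl-2-(propan-2-yl)bicyclo[3.1.0]hexane-6-carboxylate
Conditions: Dess-Martin periodinane, pyridine, CH2Cl2, 0 °C to rt (used directly after step 7)
Reagents that add atoms: none
Why: Buffered Dess-Martin oxidation converts the primary cyclopropylcarbinol into the aldehyde faster than it can relactonise.

Step 9
Reactants: 13 cyclopropane aldehyde
Product: 15 2-(tert-butoxycarbonyl)prop-2-en-1-yl (1R,2S,3S)-2-formyl-6-methylidene-3-(propan-2-yl)cyclohexane-1-carboxylate, via Z-enol 14 (not isolated)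
Conditions: toluene (dilute), BHT (cat.), sealed tube, 160 °C; then Et3N (cat.), rt
Reagents that add atoms: none
Why: On heating, the formyl oxygen on C1 takes a hydrogen from the cis methyl group on C5 through a six-membered transition state while the C1-C5 ring-fusion bond of the cyclopropane breaks (concerted six-electron retro-ene, a homo-[1,5]-hydrogen shift), so the five-membered ring takes up the apex carbon C6 and becomes the cyclohexane, with an exocyclic methylene exactly at the future carbinol carbon and the Z-enol 14 at the future allylic methine. The closest known reaction type is the thermal rearrangement of cis-2-alkylcyclopropyl aldehydes and ketones to γ,δ-unsaturated carbonyl compounds, and strain release of the bicyclo[3.1.0]hexane together with the second acceptor on C6 should lower the barrier. No ring is closed by a new bond: the six-membered ring results from cleavage of the zero-atom bridge, a one-atom ring expansion from five to six. The ester-bearing centre keeps all four of its bonds, so the configuration set in step 6 is carried over and ends cis-1,3 (diequatorial) to the isopropyl group, while the formyl-bearing centre is created on ketonisation of 14 and, being epimerisable, settles as the equatorial aldehyde trans to both neighbours. The step needs bond selectivity (C1-C5, not C5-C6 or C1-C6) and regioselectivity for the exocyclic alkene: only the methyl hydrogens lie on the cyclopropane face of the formyl group (the ring CH2 on C5 is on the other face), and an aldehyde carbonyl is a far better hydrogen acceptor than the cis ester carbonyl that would break C5-C6.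

Step 10
Reactants: 15 ring-expanded aldehyde
Product: 16 2-(tert-butoxycarbonyl)prop-2-en-1-yl (1R,2S,3S)-2-ethenyl-6-methylidene-3-(propan-2-yl)cyclohexane-1-carboxylate
Conditions: Ph3PCH3Br, KHMDS, THF, 0 °C; then 15, -78 °C to 0 °C
Reagents that add atoms: methyltriphenylphosphonium bromide, C[P+](c1ccccc1)(c1ccccc1)c1ccccc1.[Br-]
Why: Wittig methylenation of the aldehyde at low temperature outruns attack of the ylide on the ester and acrylate groups, and the adjacent centre already holds its more stable equatorial configuration.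

Step 11
Reactants: 16 triene ester
Product: 17 tert-butyl (5aR,6S,9aR)-9-methylidene-1-oxo-6-(propan-2-yl)-1,3,5a,6,7,8,9,9a-octahydro-2-benzoxepine-4-carboxylate
Conditions: second-generation Hoveyda-Grubbs catalyst (cat.), 1,4-benzoquinone (cat.), toluene (high dilution), 80 °C
Reagents that add atoms: none
Why: In this ring-closing metathesis the ruthenium carbene loads on the vinyl group and can close only onto the acrylate methylene (closure onto the ring methylidene would need a cyclobutene), and the trans-diequatorial arms give the trans-fused seven-membered lactone.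

Step 12
Reactants: 17 methylidene lactone
Product: 18 tert-butyl (5aR,6S,9R,9aR)-9-hydroxy-9-(hydroxymethyl)-1-oxo-6-(propan-2-yl)-1,3,5a,6,7,8,9,9a-octahydro-2-benzoxepine-4-carboxylate
Conditions: OsO4 (cat.), NMO, acetone-H2O, 0 °C to rt
Reagents that add atoms: N-methylmorpholine N-oxide, C[N+]1([O-])CCOCC1; water, O
Why: Upjohn dihydroxylation picks the electron-rich 1,1-disubstituted alkene over the enoate, and OsO4 approaches the methylidene of the locked chair from the equatorial direction (the axial face is screened by the axial hydrogens on C5a and C7), which sets C9 with equatorial OH and axial CH2OH.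

**Series from (S)-limonene (acid unit)**

Step 13
Reactants: 19 (S)-(-)-limonene
Product: 20 (S)-p-menth-1-ene
Conditions: H2 (1 atm), RhCl(PPh3)3 (cat.), toluene-EtOH, rt
Reagents that add atoms: none
Why: The same chemoselective homogeneous hydrogenation of the isopropenyl group as in step 1 is run on the antipode, with the stereocentre untouched.

Step 14
Reactants: 20 (S)-p-menth-1-ene
Product: 22 (3S)-6-oxo-3-(propan-2-yl)heptanal, via secondary ozonide 21 (not isolated)
Conditions: O3, CH2Cl2, -78 °C; then Me2S, -78 °C to rt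
Reagents that add atoms: ozone, [O-][O+]=O
Why: Ozonolysis with reductive work-up cleaves the only alkene and does not affect the stereocentre.

Step 15
Reactants: 22 (3S)-6-oxo-3-(propan-2-yl)heptanal
Product: 23 (5R)-2-methyl-5-(propan-2-yl)cyclopent-1-ene-1-carbaldehyde
Conditions: piperidine (cat.), AcOH (cat.), toluene, reflux (Dean-Stark)
Reagents that add atoms: none
Why: Intramolecular aldol condensation through the aldehyde enamine closes the cyclopentene, and the stereocentre is configurationally stable.

Step 16
Reactants: 23 (5R)-2-methyl-5-(propan-2-yl)cyclopent-1-ene-1-carbaldehyde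
Product: 24 [(5R)-2-methyl-5-(propan-2-yl)cyclopent-1-en-1-yl]methanol
Conditions: NaBH4, CeCl3·7H2O, MeOH, 0 °C
Reagents that add atoms: none
Why: Luche reduction gives 1,2-reduction of the enal only.

Step 17
Reactants: 24 [(5R)-2-methyl-5-(propan-2-yl)cyclopent-1-en-1-yl]methanol
Product: 26 [(5R)-2-methyl-5-(propan-2-yl)cyclopent-1-en-1-yl]methyl diazoacetate, via bromoacetate 25 (not isolated)
Conditions: BrCH2COBr, NaHCO3, MeCN, 0 °C; then TsNHNHTs, DBU, THF, 0 °C
Reagents that add atoms: bromoacetyl bromide, BrCC(Br)=O; N,N'-ditosylhydrazine, Cc1ccc(cc1)S(=O)(=O)NNS(=O)(=O)c1ccc(C)cc1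
Why: The diazoacetate synthesis from the bromoacetate by alkylation of ditosylhydrazine and sulfinate elimination runs as in step 5.

Step 18
Reactants: 26 [(5R)-2-methyl-5-(propan-2-yl)cyclopent-1-en-1-yl]methyl diazoacetate
Product: 27 tricyclic γ-lactone of (1R,2R,5R,6R)-1-(hydroxymethyl)-5-methyl-2-(propan-2-yl)bicyclo[3.1.0]hexane-6-carboxylic acid
Conditions: Rh2(OAc)4 (cat.), CH2Cl2, reflux, slow addition of 26
Reagents that add atoms: none
Why: In this rhodium-carbenoid intramolecular cyclopropanation the tether fixes the exo carbonyl and the isopropyl group directs the carbene to the opposite face, which sets three stereocentres in the mirror-image sense of step 6.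

Step 19
Reactants: 27 tricyclic γ-lactone; 10 tert-butyl 2-(bromomethyl)acrylate
Product: 29 2-(tert-butoxycarbonyl)prop-2-en-1-yl (1R,2R,5R,6R)-1-(hydroxymethyl)-5-methyl-2-(propan-2-yl)bicyclo[3.1.0]hexane-6-carboxylate, via potassium carboxylate 28 (not isolated)
Conditions: KOH (1.05 equiv), MeOH-H2O, rt; evaporate; then 10, DMF, 0 °C to rt
Reagents that add atoms: potassium hydroxide, [K+].[OH-]; tert-butyl 2-(bromomethyl)acrylate (10), C=C(CBr)C(=O)OC(C)(C)C
Why: Saponification and carboxylate O-alkylation proceed as in step 7 without touching a stereocentre.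

Step 20
Reactants: 29 hydroxy ester
Product: 30 2-(tert-butoxycarbonyl)prop-2-en-1-yl (1R,2R,5R,6R)-1-formyl-5-methyl-2-(propan-2-yl)bicyclo[3.1.0]hexane-6-carboxylate
Conditions: Dess-Martin periodinane, pyridine, CH2Cl2, 0 °C to rt
Reagents that add atoms: none
Why: Buffered Dess-Martin oxidation of the primary alcohol outruns relactonisation.

Step 21
Reactants: 30 cyclopropane aldehyde
Product: 32 2-(tert-butoxycarbonyl)prop-2-en-1-yl (1S,2R,3R)-2-formyl-6-methylidene-3-(propan-2-yl)cyclohexane-1-carboxylate, via Z-enol 31 (not isolated)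
Conditions: toluene (dilute), BHT (cat.), sealed tube, 160 °C; then Et3N (cat.), rt
Reagents that add atoms: none
Why: The same thermal retro-ene (homo-[1,5]-hydrogen shift) ring expansion as in step 9 retains the ester-bearing centre and lets the formyl-bearing centre equilibrate to the equatorial position.

Step 22
Reactants: 32 ring-expanded aldehyde
Product: 33 2-(tert-butoxycarbonyl)prop-2-en-1-yl (1S,2R,3R)-2-ethenyl-6-methylidene-3-(propan-2-yl)cyclohexane-1-carboxylate
Conditions: Ph3PCH3Br, KHMDS, THF, 0 °C; then 32, -78 °C to 0 °C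
Reagents that add atoms: methyltriphenylphosphonium bromide, C[P+](c1ccccc1)(c1ccccc1)c1ccccc1.[Br-]
Why: Wittig methylenation of the aldehyde runs at low temperature, as in step 10.

Step 23
Reactants: 33 triene ester
Product: 34 tert-butyl (5aS,6R,9aS)-9-methylidene-1-oxo-6-(propan-2-yl)-1,3,5a,6,7,8,9,9a-octahydro-2-benzoxepine-4-carboxylate
Conditions: second-generation Hoveyda-Grubbs catalyst (cat.), 1,4-benzoquinone (cat.), toluene (high dilution), 80 °C
Reagents that add atoms: none
Why: Ring-closing metathesis of the vinyl and acrylate methylene groups closes the trans-fused seven-membered lactone, as in step 11.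

Step 24
Reactants: 34 methylidene lactone tert-butyl ester
Product: 36 (5aS,6R,9aS)-9-methylidene-1-oxo-6-(propan-2-yl)-1,3,5a,6,7,8,9,9a-octahydro-2-benzoxepine-4-carboxylic acid, via trimethylsilyl ester 35 (not isolated)
Conditions: TMSOTf, 2,6-lutidine, CH2Cl2, 0 °C; then aqueous citric acid
Reagents that add atoms: none
Why: Silyl-triflate-mediated cleavage of the tert-butyl ester (transsilylation with loss of isobutene, then hydrolysis of the silyl ester on work-up) avoids strong protic acid that could shift the exocyclic alkene.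

**Union and completion**

Step 25
Reactants: 36 acid unit; 18 diol unit
Product: 37 [(5aR,6S,9R,9aR)-4-(tert-butoxycarbonyl)-9-hydroxy-1-oxo-6-(propan-2-yl)-octahydro-2-benzoxepin-9-yl]methyl (5aS,6R,9aS)-9-methylidene-1-oxo-6-(propan-2-yl)-octahydro-2-benzoxepine-4-carboxylate
Conditions: DIC, DMAP (cat.), CH2Cl2, 0 °C to rt
Reagents that add atoms: none
Why: In this Steglich esterification only the primary hydroxyl of 18 is acylated, the tertiary one is inert, and no stereocentre is involved.

Step 26
Reactants: 37 coupled methylidene ester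
Product: 38 tert-butyl ester of the target
Conditions: OsO4 (cat.), NMO, acetone-H2O, 0 °C to rt
Reagents that add atoms: N-methylmorpholine N-oxide, C[N+]1([O-])CCOCC1; water, O
Why: Upjohn dihydroxylation of the only electron-rich alkene, with the same equatorial approach of OsO4 as in step 12, sets C9 of the acid unit (9S) with equatorial OH and axial CH2OH.

Step 27
Reactants: 38 tert-butyl ester of the target
Product: 39 CNP0340505.1 (target)
Conditions: CF3CO2H, CH2Cl2, 0 °C to rt
Reagents that add atoms: none
Why: Acidolysis of the tert-butyl ester (E1 loss of isobutene) leaves the primary inter-unit ester, both lactones and both diols intact.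

**Compound list**
1 | (R)-(+)-limonene | CC1=CC[C@@H](CC1)C(C)=C | starting material
2 | (R)-p-menth-1-ene | CC1=CC[C@@H](CC1)C(C)C | intermediate
3 | secondary ozonide of 2 (both acetal carbons unassigned) | CC12CC[C@@H](C(C)C)CC(OO1)O2 | intermediate
4 | (3R)-6-oxo-3-(propan-2-yl)heptanal | O=CC[C@@H](CCC(C)=O)C(C)C | intermediate
5 | (5S)-2-methyl-5-(propan-2-yl)cyclopent-1-ene-1-carbaldehyde | O=CC1=C(C)CC[C@H]1C(C)C | intermediate
6 | [(5S)-2-methyl-5-(propan-2-yl)cyclopent-1-en-1-yl]methanol | OCC1=C(C)CC[C@H]1C(C)C | intermediate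
7 | bromoacetate of 6 | BrCC(=O)OCC1=C(C)CC[C@H]1C(C)C | intermediate
8 | diazoacetate of 6 | [N-]=[N+]=CC(=O)OCC1=C(C)CC[C@H]1C(C)C | intermediate
9 | tricyclic γ-lactone (1S,2S,5S,6S; cyclopropane anti to isopropyl, carbonyl exo) | CC(C)[C@@H]1CC[C@@]2(C)[C@@H]3C(=O)OC[C@]123 | intermediate
10 | tert-butyl 2-(bromomethyl)acrylate | C=C(CBr)C(=O)OC(C)(C)C | starting material
11 | potassium (1S,2S,5S,6S)-1-(hydroxymethyl)-5-methyl-2-(propan-2-yl)bicyclo[3.1.0]hexane-6-carboxylate | CC(C)[C@@H]1CC[C@@]2(C)[C@H](C(=O)[O-])[C@@]12CO.[K+] | intermediate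
12 | 2-(tert-butoxycarbonyl)allyl ester of the acid of 11 | CC(C)[C@@H]1CC[C@@]2(C)[C@H](C(=O)OCC(=C)C(=O)OC(C)(C)C)[C@@]12CO | intermediate
13 | 1-formyl analogue of 12 (1S,2S,5S,6S) | CC(C)[C@@H]1CC[C@@]2(C)[C@H](C(=O)OCC(=C)C(=O)OC(C)(C)C)[C@@]12C=O | intermediate
14 | Z-enol of 15 (hydroxymethylidene cis to the ester-bearing carbon) | CC(C)[C@@H]1CCC(=C)[C@H](C(=O)OCC(=C)C(=O)OC(C)(C)C)/C1=C\O | intermediate
15 | (1R,2S,3S)-2-formyl-6-methylidene-3-(propan-2-yl)cyclohexane-1-carboxylate, 2-(tert-butoxycarbonyl)allyl ester | CC(C)[C@@H]1CCC(=C)[C@H](C(=O)OCC(=C)C(=O)OC(C)(C)C)[C@H]1C=O | intermediate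
16 | (1R,2S,3S)-2-ethenyl analogue of 15 | CC(C)[C@@H]1CCC(=C)[C@H](C(=O)OCC(=C)C(=O)OC(C)(C)C)[C@H]1C=C | intermediate
17 | tert-butyl (5aR,6S,9aR)-9-methylidene-1-oxo-6-(propan-2-yl)octahydro-2-benzoxepine-4-carboxylate | CC(C)[C@@H]1CCC(=C)[C@@H]2C(=O)OCC(C(=O)OC(C)(C)C)=C[C@@H]12 | intermediate
18 | tert-butyl (5aR,6S,9R,9aR)-9-hydroxy-9-(hydroxymethyl)-1-oxo-6-(propan-2-yl)octahydro-2-benzoxepine-4-carboxylate | CC(C)[C@@H]1CC[C@](O)(CO)[C@@H]2C(=O)OCC(C(=O)OC(C)(C)C)=C[C@@H]12 | intermediate
19 | (S)-(-)-limonene | CC1=CC[C@H](CC1)C(C)=C | starting material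
20 | (S)-p-menth-1-ene | CC1=CC[C@H](CC1)C(C)C | intermediate
21 | secondary ozonide of 20 | CC12CC[C@H](C(C)C)CC(OO1)O2 | intermediate
22 | (3S)-6-oxo-3-(propan-2-yl)heptanal | O=CC[C@H](CCC(C)=O)C(C)C | intermediate
23 | (5R)-2-methyl-5-(propan-2-yl)cyclopent-1-ene-1-carbaldehyde | O=CC1=C(C)CC[C@@H]1C(C)C | intermediate
24 | [(5R)-2-methyl-5-(propan-2-yl)cyclopent-1-en-1-yl]methanol | OCC1=C(C)CC[C@@H]1C(C)C | intermediate
25 | bromoacetate of 24 | BrCC(=O)OCC1=C(C)CC[C@@H]1C(C)C | intermediate
26 | diazoacetate of 24 | [N-]=[N+]=CC(=O)OCC1=C(C)CC[C@@H]1C(C)C | intermediate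
27 | tricyclic γ-lactone (1R,2R,5R,6R), enantiomer of 9 | CC(C)[C@H]1CC[C@]2(C)[C@H]3C(=O)OC[C@@]123 | intermediate
28 | potassium carboxylate, enantiomer of 11 | CC(C)[C@H]1CC[C@]2(C)[C@@H](C(=O)[O-])[C@]12CO.[K+] | intermediate
29 | hydroxy ester, enantiomer of 12 | CC(C)[C@H]1CC[C@]2(C)[C@@H](C(=O)OCC(=C)C(=O)OC(C)(C)C)[C@]12CO | intermediate
30 | cyclopropane aldehyde, enantiomer of 13 | CC(C)[C@H]1CC[C@]2(C)[C@@H](C(=O)OCC(=C)C(=O)OC(C)(C)C)[C@]12C=O | intermediate
31 | Z-enol, enantiomer of 14 | CC(C)[C@H]1CCC(=C)[C@@H](C(=O)OCC(=C)C(=O)OC(C)(C)C)/C1=C\O | intermediate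
32 | (1S,2R,3R)-aldehyde, enantiomer of 15 | CC(C)[C@H]1CCC(=C)[C@@H](C(=O)OCC(=C)C(=O)OC(C)(C)C)[C@@H]1C=O | intermediate
33 | (1S,2R,3R)-triene ester, enantiomer of 16 | CC(C)[C@H]1CCC(=C)[C@@H](C(=O)OCC(=C)C(=O)OC(C)(C)C)[C@@H]1C=C | intermediate
34 | tert-butyl (5aS,6R,9aS)-9-methylidene-1-oxo-6-(propan-2-yl)octahydro-2-benzoxepine-4-carboxylate | CC(C)[C@H]1CCC(=C)[C@H]2C(=O)OCC(C(=O)OC(C)(C)C)=C[C@H]12 | intermediate
35 | trimethylsilyl ester corresponding to 34 | CC(C)[C@H]1CCC(=C)[C@H]2C(=O)OCC(C(=O)O[Si](C)(C)C)=C[C@H]12 | intermediate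
36 | (5aS,6R,9aS)-9-methylidene-1-oxo-6-(propan-2-yl)octahydro-2-benzoxepine-4-carboxylic acid | CC(C)[C@H]1CCC(=C)[C@H]2C(=O)OCC(C(=O)O)=C[C@H]12 | intermediate
37 | coupled ester (acid unit still 9-methylidene, alcohol unit as tert-butyl ester) | CC(C)[C@H]1CCC(=C)[C@H]2C(=O)OCC(C(=O)OC[C@@]3(O)CC[C@@H](C(C)C)[C@@H]4C=C(C(=O)OC(C)(C)C)COC(=O)[C@H]43)=C[C@H]12 | intermediate
38 | tert-butyl ester of the target | CC(C)[C@H]1CC[C@@](O)(CO)[C@H]2C(=O)OCC(C(=O)OC[C@@]3(O)CC[C@@H](C(C)C)[C@@H]4C=C(C(=O)OC(C)(C)C)COC(=O)[C@H]43)=C[C@H]12 | intermediate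
39 | CNP0340505.1 | CC(C)[C@H]1CC[C@@](O)(CO)[C@H]2C(=O)OCC(C(=O)OC[C@@]3(O)CC[C@@H](C(C)C)[C@@H]4C=C(C(=O)O)COC(=O)[C@H]43)=C[C@H]12 | target

**Step count**
Total step count: 27. Longest linear sequence: 15 steps (steps 1 to 12, then 25 to 27; the series 13 to 24, then 25 to 27, is equally long).

**Steps most likely to fail**

Step 9. The hydrogen shift may need a temperature at which the tert-butyl ester loses isobutene or the acrylate unit polymerises before the cyclopropane opens. The fallback carries a thermally inert ester through the pyrolysis and installs the acrylate afterwards. It sets out from 9 and comes back at 16.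
- Salt 11 (from 9 and KOH) is alkylated with allyl bromide to allyl (1S,2S,5S,6S)-1-(hydroxymethyl)-5-methyl-2-(propan-2-yl)bicyclo[3.1.0]hexane-6-carboxylate F1.
- Dess-Martin oxidation gives the cyclopropane aldehyde F2.
- Heating at a higher temperature in o-dichlorobenzene passes through the Z-enol F3 to the ring-expanded allyl (1R,2S,3S)-2-formyl-6-methylidene-3-(propan-2-yl)cyclohexane-1-carboxylate F4.
- Wittig methylenation gives the vinyl allyl ester F5.
- Pd(PPh3)4 and morpholine release the acid F6.
- Alkylation of F6 with 10 and K2CO3 in DMF returns to 16.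

Step 6. Carbene dimerisation and slow addition to the tetrasubstituted alkene may erode the cyclopropanation. The fallback uses a more robust diazomalonate that tolerates forcing conditions. It sets out from 6 and comes back at 9.
- Alcohol 6 is acylated with methyl malonyl chloride to the mixed malonate F7.
- Diazo transfer (p-acetamidobenzenesulfonyl azide, Et3N) gives the diazomalonate F8.
- Cu(acac)2 in refluxing toluene closes the cyclopropane lactone methyl ester F9.
- Krapcho demethoxycarbonylation (LiCl, wet DMSO, heat) removes the extra ester and returns to 9. The lactone ring keeps the remaining carbonyl exo, so no stereochemical question arises.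

Step 25. Acylation of the neopentyl-type primary hydroxyl may be slow. That leaves time for rearrangement of the activated acid to an N-acylurea and for DMAP-induced translactonisation of the diol onto the C1 carbonyl. The fallback reverses the polarity of the union. It sets out from 18 and 36 and comes back at 37.
- Diol 18 is converted with MsCl and Et3N at low temperature into the primary mesylate F10.
- K2CO3 in MeCN closes F10 to the spiro-epoxide F11, with C9 untouched.
- Acid 36 with Cs2CO3 in DMF opens F11 at the CH2 terminus (SN2) and returns to 37.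

**Further compounds**
F1 | step 9 | allyl (1S,2S,5S,6S)-1-(hydroxymethyl)-5-methyl-2-(propan-2-yl)bicyclo[3.1.0]hexane-6-carboxylate | CC(C)[C@@H]1CC[C@@]2(C)[C@H](C(=O)OCC=C)[C@@]12CO
F2 | step 9 | allyl (1S,2S,5S,6S)-1-formyl-5-methyl-2-(propan-2-yl)bicyclo[3.1.0]hexane-6-carboxylate | CC(C)[C@@H]1CC[C@@]2(C)[C@H](C(=O)OCC=C)[C@@]12C=O
F3 | step 9 | Z-enol of F4 | CC(C)[C@@H]1CCC(=C)[C@H](C(=O)OCC=C)/C1=C\O
F4 | step 9 | allyl (1R,2S,3S)-2-formyl-6-methylidene-3-(propan-2-yl)cyclohexane-1-carboxylate | CC(C)[C@@H]1CCC(=C)[C@H](C(=O)OCC=C)[C@H]1C=O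
F5 | step 9 | allyl (1R,2S,3S)-2-ethenyl-6-methylidene-3-(propan-2-yl)cyclohexane-1-carboxylate | CC(C)[C@@H]1CCC(=C)[C@H](C(=O)OCC=C)[C@H]1C=C
F6 | step 9 | (1R,2S,3S)-2-ethenyl-6-methylidene-3-(propan-2-yl)cyclohexane-1-carboxylic acid | CC(C)[C@@H]1CCC(=C)[C@H](C(=O)O)[C@H]1C=C
F7 | step 6 | methyl [(5S)-2-methyl-5-(propan-2-yl)cyclopent-1-en-1-yl]methyl malonate | COC(=O)CC(=O)OCC1=C(C)CC[C@H]1C(C)C
F8 | step 6 | corresponding diazomalonate | COC(=O)C(=[N+]=[N-])C(=O)OCC1=C(C)CC[C@H]1C(C)C
F9 | step 6 | tricyclic lactone carrying an endo methoxycarbonyl group on the apex carbon | CC(C)[C@@H]1CC[C@@]2(C)[C@]3(C(=O)OC)C(=O)OC[C@]123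
F10 | step 25 | primary mesylate of 18 | CC(C)[C@@H]1CC[C@](O)(COS(C)(=O)=O)[C@@H]2C(=O)OCC(C(=O)OC(C)(C)C)=C[C@@H]12
F11 | step 25 | spiro-epoxide from F10 (5aR,6S,9R,9aR) | CC(C)[C@@H]1CC[C@]3(CO3)[C@@H]2C(=O)OCC(C(=O)OC(C)(C)C)=C[C@@H]12
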